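Conventions: benzofuran numbering is used for the core (O1, C2, C3, C3a, C4–C7, C7a). Ring A is the benzo ring, ring B the dihydrofuran ring, ring C the 4-hydroxy-3-methoxyphenyl group on C2 (its carbons are primed), ring D the 4-hydroxybenzoyl group. TBS = tert-butyldimethylsilyl, TIPS = triisopropylsilyl.

## Analysis of the target

Target 25 is a phenylcoumaran neolignan: a 2,3-dihydrobenzofuran whose ring B carries ring C on C2 and a 4-hydroxybenzoyloxymethyl group (ring D) on C3, and whose ring A carries a methoxyl on C7 and a (Z)-3-oxoprop-1-enyl chain on C5. The two stereocentres, C2 (S) and C3 (R), are adjacent and benzylic, and their substituents stand trans across ring B; the third stereo-element is the Z double bond. The sensitive groups are the (Z)-enal (isomerisation to E by acid, base, light or reversible conjugate addition), the two free phenols, the primary benzoate (hydrolysis, acyl shift) and the O1–C2 bond, a benzylic aryl ether para to a free phenol that can reopen through a quinone methide. The synthesis is hard because absolute control is needed at two contiguous benzylic carbons without functional handles, because a thermodynamically disfavoured Z-enal must appear late beside free phenols, and because the ester rules out hydrolytic or strongly reducing deprotections once it is in place. The plan rests on the hydroxyl on C4′ of ring C, which stands exactly para to C2: as a phenoxide it lets C2 become the exocyclic carbon of a p-quinone methide, which the oxygen on C7a of ring A can capture. C2 therefore needs no control before ring closure; only C3 has to be set in the absolute sense, and C2 follows from it. C5 lies para to O1 and can hold a bromide through the whole sequence as a placeholder for the side chain.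

## Retrosynthetic reasoning

Side chain at C5. The (Z)-enal of 25 is the most fragile group and is made last. It is taken back to the (Z)-allylic alcohol 24, then to alkynol 23 by a cis-semireduction, and the C5–C(sp) bond of 23 is cut to give aryl bromide 21 and propargyl alcohol 22. The cut is placed here because the bromide is inert to everything before it and the three carbons come from one commercial unit. The forward steps must couple an electron-rich aryl bromide in the presence of free phenols, stop the reduction at the alkene, and oxidise the allylic alcohol without touching the double-bond geometry.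

O1–C2 bond. Bromide 21 is opened at O1–C2 to the acyclic benzylic acetate 18, by way of triphenol 19 and p-quinone methide 20. No other bond of ring B can be formed with C2 passing through a planar stage, and this is what removes the need to control C2 in the precursor. A second gain is that the one operation that closes the ring also frees all three phenols, so no deprotection is left for the end. The forward reaction must form the quinone methide faster than the esters are cleaved, and must close trans to the C3 substituent.

The two acyl groups. Acetate 18 is taken back to alcohol 17, and the primary ester of 17 is cut to diol 13 and acid 16, which comes from 4-hydroxybenzoic acid 14. The benzoate is part of the target and is put on before ring closure, so the delicate products are never acylated. The acetate is only the leaving group. The forward steps must tell the primary hydroxyl from the hindered secondary benzylic one.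

C2–C3 bond. Diol 13 is taken back to the aldol adduct 12 and cut between the carbinol carbon and the aryl-bearing carbon, which gives imide 8 and aldehyde 10, the latter from vanillin 9. In 12 the future C3 is alpha to an acyl group, so it can be set by the auxiliary 6 in a syn-aldol reaction. An enantioselective ketone reduction at this stage would instead fix the carbinol carbon, which is the centre that step 12 erases. A further gain is that all stereoisomers of 12 are diastereomers, so the purity at C3 can be raised by chromatography before the auxiliary is removed.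

Ring A acetic acid unit. Imide 8 is cut at the N–acyl bond to acid 5 and oxazolidinone 6. Acid 5 is taken back through aldehyde 4 and enol ether 3 to the silylated aldehyde 2, and so to 5-bromo-o-vanillin 1. This starting material already holds the bromide (future C5), the methoxyl (future C7) and the phenol oxygen (future O1) in the right places, so only a one-carbon homologation of its formyl group is needed.

## Alternatives that were turned down

Alternative 1: Ring A is dismantled at C6–C7, C4–C5 and C3a–C4, which leaves a dihydrofuran that already holds C2 and C3. In the forward direction the Cr(CO)5 methoxycarbene complex A2 (zerovalent chromium, carbene carbon on C5 of the dihydrofuran) would take up 3,3-diethoxypropyne A3 and one CO ligand in a Dötz benzannulation and give phenol A1.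
- For it: both stereocentres are made on a saturated ring before any benzylic position exists, the C7 methoxyl comes from the carbene, and C5 arrives at the aldehyde oxidation level. It does not depend on a diastereoselective ring closure, and on that point it is stronger than the chosen route.
- Against it: A2 needs its own enantioselective synthesis of a 2-aryl-3-substituted 2,3-dihydrofuran, which is an acid-labile enol ether with a benzylic C–O bond, then metalation and stoichiometric chromium. The surplus C4 hydroxyl of A1 costs two more steps. The aldehyde still needs a Z-selective two-carbon olefination, and the silyl groups must be exchanged for the benzoate and the free phenol next to the finished enal.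
- Comparison: the chosen strategy offers a much shorter path from commercial aromatics to the ring-closed, fully deprotected core 21, with ring A taken intact from 1.

Alternative 2: Ring B is cut at both C2–C3 and O1–C2, into a ring A o-quinone methide and a ring C benzylic ylide. In the forward direction a carbonate base would eliminate sulfinate from sulfone A5 and deprotonate sulfonium salt A6; the ylide carbon adds to the exocyclic carbon (C3) and the phenoxide then displaces the sulfide at C2, which gives A4.
- For it: two bonds and the ring are formed in one operation from two simple aromatics, the trans arrangement follows from the displacement geometry, and the bromide handle is the same as in 21. In step economy it is stronger than the chosen route.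
- Against it: the absolute configuration has no dependable source. It would have to come from a chiral sulfide or a chiral catalyst acting on an electron-rich, semi-stabilised benzyl ylide and an alkyl-substituted o-quinone methide. That quinone methide has hydrogens next to its exocyclic carbon and can escape by a 1,5-hydrogen shift to a vinyl phenol. After A4, three protecting-group operations remain.
- Comparison: the chosen strategy spends more steps before ring closure, but takes the configuration of C3 from an auxiliary-controlled aldol reaction and lets C2 follow by substrate control.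

Alternative 3: The aryl ether bond O1–C7a is cut. In the forward direction the C2 alkoxide of the syn diol monoether A8, made with a strong amide base, would displace fluoride at C7a, activated by the para formyl group, and give A7.
- For it: both stereocentres are set in the acyclic precursor and are not touched by the ring closure, so the stereochemical outcome is settled beforehand; on that point it is stronger than the chosen route. C5 already carries a carbon at the aldehyde level.
- Against it: the ring A unit is a 2-fluoro-3-methoxy-5-formylphenylacetic acid derivative with no short commercial source. The fluoride is activated by a single formyl group and flanked by a donating methoxyl, so the substitution is slow, while the alkoxide can add to the aldehyde and start hydride-transfer side reactions. Both C2 and C3 must now be correct, so the convergence at C2 is lost. The end game needs a Z-selective olefination and a protecting-group exchange beside the enal.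
- Comparison: the chosen strategy needs only C3 to be correct, starts from a commercial ring A aldehyde, and has no protecting group left when the enal is made.

Key step: step 12

Assumption: imide 8 is taken to follow the usual course of boron aldol reactions of N-acyl oxazolidinones (Z-enolate, syn adduct, attack on the face away from the benzyl group). The configuration of the carbinol carbon does not matter, because step 12 erases it.

## Route

Step 1
Reactants: 1 5-bromo-2-hydroxy-3-methoxybenzaldehyde (5-bromo-o-vanillin)
Product: 2 5-bromo-2-(tert-butyldimethylsilyloxy)-3-methoxybenzaldehyde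
Conditions: TBSCl, imidazole, DMF, rt
Reagents that add atoms: tert-butyldimethylsilyl chloride, CC(C)(C)[Si](C)(C)Cl
Why: Imidazole-promoted O-silylation of an acidic phenol; the resulting aryl silyl ether is flanked on both sides and should be hindered enough to last until step 12.

Step 2
Reactants: 2 5-bromo-2-(tert-butyldimethylsilyloxy)-3-methoxybenzaldehyde
Product: 3 tert-butyl[4-bromo-2-methoxy-6-(2-methoxyethenyl)phenoxy]dimethylsilane (E/Z mixture)
Conditions: MeOCH2PPh3Cl, KN(SiMe3)2, THF, 0 °C to rt
Reagents that add atoms: (methoxymethyl)triphenylphosphonium chloride, COC[P+](c1ccccc1)(c1ccccc1)c1ccccc1.[Cl-]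
Why: Wittig methoxymethylenation with a non-nucleophilic amide base that should not attack silicon; both enol ether isomers converge in step 3, so the geometry does not matter.

Step 3
Reactants: 3 tert-butyl[4-bromo-2-methoxy-6-(2-methoxyethenyl)phenoxy]dimethylsilane (E/Z mixture)
Product: 4 2-[5-bromo-2-(tert-butyldimethylsilyloxy)-3-methoxyphenyl]acetaldehyde
Conditions: CF3CO2H, H2O, CH2Cl2, 0 °C to rt
Reagents that add atoms: water, O
Why: Acid-catalysed enol ether hydrolysis (protonation at the benzylic carbon, collapse of the hemiacetal); the hindered aryl silyl ether should tolerate brief aqueous acid, and the aldehyde is carried on without storage.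

Step 4
Reactants: 4 2-[5-bromo-2-(tert-butyldimethylsilyloxy)-3-methoxyphenyl]acetaldehyde
Product: 5 2-[5-bromo-2-(tert-butyldimethylsilyloxy)-3-methoxyphenyl]acetic acid
Conditions: NaClO2, NaH2PO4, 2-methyl-2-butene, t-BuOH/H2O, rt
Reagents that add atoms: sodium chlorite, [Na+].[O-]Cl=O
Why: Pinnick oxidation; the buffered chlorite oxidises only the aldehyde, and the alkene scavenger removes the hypochlorite that could otherwise chlorinate the electron-rich ring A.

Step 5
Reactants: 5 2-[5-bromo-2-(tert-butyldimethylsilyloxy)-3-methoxyphenyl]acetic acid; 6 (S)-4-benzyl-2-oxazolidinone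
Product: 8 (S)-4-benzyl-3-{2-[5-bromo-2-(tert-butyldimethylsilyloxy)-3-methoxyphenyl]acetyl}oxazolidin-2-one, via mixed pivalic anhydride 7 (not isolated)
Conditions: t-BuCOCl, Et3N, THF, −20 °C; then 6, LiCl, −20 °C to rt
Reagents that add atoms: none
Why: N-acylation of the oxazolidinone through a mixed anhydride; the hindered pivaloyl carbonyl directs attack to the arylacetyl carbonyl, and LiCl/Et3N activation avoids any organolithium near the aryl bromide.

Step 6
Reactants: 9 vanillin (4-hydroxy-3-methoxybenzaldehyde)
Product: 10 4-(tert-butyldimethylsilyloxy)-3-methoxybenzaldehyde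
Conditions: TBSCl, imidazole, DMF, rt
Reagents that add atoms: tert-butyldimethylsilyl chloride, CC(C)(C)[Si](C)(C)Cl
Why: Routine phenol silylation; the silyl group masks the ring C phenol until it is needed as the phenoxide trigger in step 12.

Step 7
Reactants: 8 (S)-4-benzyl-3-{2-[5-bromo-2-(tert-butyldimethylsilyloxy)-3-methoxyphenyl]acetyl}oxazolidin-2-one; 10 4-(tert-butyldimethylsilyloxy)-3-methoxybenzaldehyde
Product: 12 (S)-4-benzyl-3-{(2S,3S)-2-[5-bromo-2-(tert-butyldimethylsilyloxy)-3-methoxyphenyl]-3-hydroxy-3-[4-(tert-butyldimethylsilyloxy)-3-methoxyphenyl]propanoyl}oxazolidin-2-one, via boron Z-enolate 11 (not isolated)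
Conditions: n-Bu2BOTf, i-Pr2NEt, CH2Cl2, −78 to 0 °C; then 10, −78 to 0 °C; pH 7 buffer, MeOH, H2O2, 0 °C
Reagents that add atoms: none
Why: Evans syn-aldol reaction: the Z-boron enolate 11 reacts through a chair Zimmerman–Traxler transition state with the aldehyde on the enolate face away from the benzyl group, which should set the aryl-bearing carbon (the future C3) as S in 12 and the carbinol syn to it; any minor stereoisomer is a diastereomer and can be removed here.

Step 8
Reactants: 12 (S)-4-benzyl-3-{(2S,3S)-2-[5-bromo-2-(tert-butyldimethylsilyloxy)-3-methoxyphenyl]-3-hydroxy-3-[4-(tert-butyldimethylsilyloxy)-3-methoxyphenyl]propanoyl}oxazolidin-2-one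
Product: 13 (1S,2R)-2-[5-bromo-2-(tert-butyldimethylsilyloxy)-3-methoxyphenyl]-1-[4-(tert-butyldimethylsilyloxy)-3-methoxyphenyl]propane-1,3-diol
Conditions: LiBH4, MeOH (1 equiv), THF, 0 °C
Reagents that add atoms: none
Why: Reductive removal of the auxiliary by hydride attack at the exocyclic imide carbonyl; low temperature should keep retro-aldol cleavage and epimerisation of the alpha-aryl centre in check, and the descriptor of that carbon changes from S to R only because CH2OH ranks below the carbinol carbon.

Step 9
Reactants: 14 4-hydroxybenzoic acid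
Product: 16 4-(tert-butyldimethylsilyloxy)benzoic acid, via silyl ester 15 (not isolated)
Conditions: TBSCl (excess), imidazole, DMF, rt; then AcOH/THF/H2O, rt
Reagents that add atoms: tert-butyldimethylsilyl chloride, CC(C)(C)[Si](C)(C)Cl
Why: Exhaustive silylation followed by selective hydrolysis of the silyl ester, which is far more labile than the aryl silyl ether under mild aqueous acid.

Step 10
Reactants: 13 (1S,2R)-2-[5-bromo-2-(tert-butyldimethylsilyloxy)-3-methoxyphenyl]-1-[4-(tert-butyldimethylsilyloxy)-3-methoxyphenyl]propane-1,3-diol; 16 4-(tert-butyldimethylsilyloxy)benzoic acid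
Product: 17 (2R,3S)-2-[5-bromo-2-(tert-butyldimethylsilyloxy)-3-methoxyphenyl]-3-hydroxy-3-[4-(tert-butyldimethylsilyloxy)-3-methoxyphenyl]propyl 4-(tert-butyldimethylsilyloxy)benzoate
Conditions: EDC·HCl, DMAP (cat.), CH2Cl2, 0 °C
Reagents that add atoms: none
Why: Steglich esterification under kinetic control; with the acid as limiting reagent at low temperature the primary hydroxyl should react well ahead of the secondary benzylic one, which is flanked by two aryl-bearing carbons.

Step 11
Reactants: 17 (2R,3S)-2-[5-bromo-2-(tert-butyldimethylsilyloxy)-3-methoxyphenyl]-3-hydroxy-3-[4-(tert-butyldimethylsilyloxy)-3-methoxyphenyl]propyl 4-(tert-butyldimethylsilyloxy)benzoate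
Product: 18 (2R,3S)-3-acetoxy-2-[5-bromo-2-(tert-butyldimethylsilyloxy)-3-methoxyphenyl]-3-[4-(tert-butyldimethylsilyloxy)-3-methoxyphenyl]propyl 4-(tert-butyldimethylsilyloxy)benzoate
Conditions: Ac2O, pyridine, DMAP (cat.), CH2Cl2, 0 °C to rt
Reagents that add atoms: acetic anhydride, CC(=O)OC(C)=O
Why: DMAP-catalysed acetylation of the secondary benzylic alcohol installs the leaving group for step 12; fast acylation should outrun a 1,3-shift of the benzoate.

Step 12
Reactants: 18 (2R,3S)-3-acetoxy-2-[5-bromo-2-(tert-butyldimethylsilyloxy)-3-methoxyphenyl]-3-[4-(tert-butyldimethylsilyloxy)-3-methoxyphenyl]propyl 4-(tert-butyldimethylsilyloxy)benzoate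
Product: 21 [(2S,3R)-5-bromo-2-(4-hydroxy-3-methoxyphenyl)-7-methoxy-2,3-dihydrobenzofuran-3-yl]methyl 4-hydroxybenzoate, via triphenol acetate 19 (not isolated), via p-quinone methide 20 (not isolated)
Conditions: Bu4NF (3.5 equiv), THF, 0 °C to rt; aq. NH4Cl
Reagents that add atoms: none
Why: Fluoride cleaves the three aryl silyl ethers and gives 19 as its phenoxides. The ring C phenoxide, para to C2, then expels the benzylic acetate in a 1,6-elimination to the p-quinone methide 20, in which C2 is trigonal. The ring A phenoxide on C7a adds to the exocyclic carbon C2 in a 5-exo-trig oxa-conjugate addition that forms O1–C2, closes ring B and rearomatises ring C. The closest known reaction type is the fluoride- or base-triggered formation of p-quinone methides from 4-silyloxybenzyl esters with intramolecular phenol addition, the ring-closing half of phenylcoumaran formation. Because C2 passes through the planar stage, both C2 epimers of 18 would converge, and C3 carries no leaving group and should keep its configuration as long as cyclisation outruns tautomerisation of 20 to a stilbene. The new stereocentre C2 is set by substrate control from C3: ring C and the C3 acyloxymethyl group take opposite faces of the forming ring, and the trans isomer is also the more stable one, reachable by reversible ring opening under the phenoxide conditions. The step needs elimination to be faster than ester cleavage, which the phenoxide form of ring D (a deactivated benzoate) and the speed of the five-membered closure should secure.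

Step 13
Reactants: 21 [(2S,3R)-5-bromo-2-(4-hydroxy-3-methoxyphenyl)-7-methoxy-2,3-dihydrobenzofuran-3-yl]methyl 4-hydroxybenzoate; 22 propargyl alcohol (prop-2-yn-1-ol)
Product: 23 [(2S,3R)-2-(4-hydroxy-3-methoxyphenyl)-5-(3-hydroxyprop-1-yn-1-yl)-7-methoxy-2,3-dihydrobenzofuran-3-yl]methyl 4-hydroxybenzoate
Conditions: Pd(PhCN)2Cl2 (cat.), [HP(t-Bu)3]BF4 (cat.), CuI (cat.), i-Pr2NH, 1,4-dioxane, rt to 40 °C
Reagents that add atoms: none
Why: Sonogashira coupling; zerovalent palladium carrying the electron-rich P(t-Bu)3 should insert into the electron-rich C5–Br bond near room temperature, and free phenols and esters are tolerated by the mild amine base.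

Step 14
Reactants: 23 [(2S,3R)-2-(4-hydroxy-3-methoxyphenyl)-5-(3-hydroxyprop-1-yn-1-yl)-7-methoxy-2,3-dihydrobenzofuran-3-yl]methyl 4-hydroxybenzoate
Product: 24 [(2S,3R)-2-(4-hydroxy-3-methoxyphenyl)-5-[(Z)-3-hydroxyprop-1-en-1-yl]-7-methoxy-2,3-dihydrobenzofuran-3-yl]methyl 4-hydroxybenzoate
Conditions: H2 (1 atm), Pd/CaCO3 poisoned with Pb(OAc)2, quinoline, EtOAc, rt
Reagents that add atoms: none
Why: Lindlar-type semihydrogenation; syn delivery of hydrogen on the poisoned palladium surface should give the Z-alkene, quinoline holds back over-reduction, and the benzylic C–O bonds are not cleaved by this catalyst.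

Step 15
Reactants: 24 [(2S,3R)-2-(4-hydroxy-3-methoxyphenyl)-5-[(Z)-3-hydroxyprop-1-en-1-yl]-7-methoxy-2,3-dihydrobenzofuran-3-yl]methyl 4-hydroxybenzoate
Product: 25 [(2S,3R)-2-(4-hydroxy-3-methoxyphenyl)-7-methoxy-5-[(Z)-3-oxoprop-1-en-1-yl]-2,3-dihydrobenzofuran-3-yl]methyl 4-hydroxybenzoate
Conditions: activated MnO2, CH2Cl2, rt, exclusion of light
Reagents that add atoms: none
Why: MnO2 oxidation of an allylic alcohol on a neutral oxide surface, with no acid, base or soluble nucleophile that could turn the Z-enal into the E isomer; phenols are oxidised much more slowly under these conditions, so short contact and filtration should deliver 25.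

## Compound list

1 | 5-bromo-2-hydroxy-3-methoxybenzaldehyde (5-bromo-o-vanillin) | O=Cc1cc(Br)cc(OC)c1O | starting material
2 | 5-bromo-2-(tert-butyldimethylsilyloxy)-3-methoxybenzaldehyde | COc1cc(Br)cc(C=O)c1O[Si](C)(C)C(C)(C)C | intermediate
3 | tert-butyl[4-bromo-2-methoxy-6-(2-methoxyethenyl)phenoxy]dimethylsilane (E/Z mixture, geometry not defined) | COC=Cc1cc(Br)cc(OC)c1O[Si](C)(C)C(C)(C)C | intermediate
4 | 2-[5-bromo-2-(tert-butyldimethylsilyloxy)-3-methoxyphenyl]acetaldehyde | COc1cc(Br)cc(CC=O)c1O[Si](C)(C)C(C)(C)C | intermediate
5 | 2-[5-bromo-2-(tert-butyldimethylsilyloxy)-3-methoxyphenyl]acetic acid | COc1cc(Br)cc(CC(=O)O)c1O[Si](C)(C)C(C)(C)C | intermediate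
6 | (S)-4-benzyl-2-oxazolidinone | O=C1N[C@@H](Cc2ccccc2)CO1 | starting material
7 | 2-[5-bromo-2-(tert-butyldimethylsilyloxy)-3-methoxyphenyl]acetic pivalic anhydride | COc1cc(Br)cc(CC(=O)OC(=O)C(C)(C)C)c1O[Si](C)(C)C(C)(C)C | intermediate (not isolated)
8 | (S)-4-benzyl-3-{2-[5-bromo-2-(tert-butyldimethylsilyloxy)-3-methoxyphenyl]acetyl}oxazolidin-2-one | COc1cc(Br)cc(CC(=O)N2[C@@H](Cc3ccccc3)COC2=O)c1O[Si](C)(C)C(C)(C)C | intermediate
9 | vanillin (4-hydroxy-3-methoxybenzaldehyde) | COc1cc(C=O)ccc1O | starting material
10 | 4-(tert-butyldimethylsilyloxy)-3-methoxybenzaldehyde | COc1cc(C=O)ccc1O[Si](C)(C)C(C)(C)C | intermediate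
11 | di-n-butylboron (Z)-enolate of 8 | CCCCB(CCCC)O/C(=C\c1cc(Br)cc(OC)c1O[Si](C)(C)C(C)(C)C)N1[C@@H](Cc2ccccc2)COC1=O | intermediate (not isolated)
12 | (S)-4-benzyl-3-{(2S,3S)-2-[5-bromo-2-(tert-butyldimethylsilyloxy)-3-methoxyphenyl]-3-hydroxy-3-[4-(tert-butyldimethylsilyloxy)-3-methoxyphenyl]propanoyl}oxazolidin-2-one | COc1cc([C@@H](O)[C@@H](C(=O)N2[C@@H](Cc3ccccc3)COC2=O)c2cc(Br)cc(OC)c2O[Si](C)(C)C(C)(C)C)ccc1O[Si](C)(C)C(C)(C)C | intermediate
13 | (1S,2R)-2-[5-bromo-2-(tert-butyldimethylsilyloxy)-3-methoxyphenyl]-1-[4-(tert-butyldimethylsilyloxy)-3-methoxyphenyl]propane-1,3-diol | COc1cc([C@@H](O)[C@@H](CO)c2cc(Br)cc(OC)c2O[Si](C)(C)C(C)(C)C)ccc1O[Si](C)(C)C(C)(C)C | intermediate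
14 | 4-hydroxybenzoic acid | O=C(O)c1ccc(O)cc1 | starting material
15 | tert-butyldimethylsilyl 4-(tert-butyldimethylsilyloxy)benzoate | CC(C)(C)[Si](C)(C)OC(=O)c1ccc(O[Si](C)(C)C(C)(C)C)cc1 | intermediate (not isolated)
16 | 4-(tert-butyldimethylsilyloxy)benzoic acid | O=C(O)c1ccc(O[Si](C)(C)C(C)(C)C)cc1 | intermediate
17 | (2R,3S)-2-[5-bromo-2-(tert-butyldimethylsilyloxy)-3-methoxyphenyl]-3-hydroxy-3-[4-(tert-butyldimethylsilyloxy)-3-methoxyphenyl]propyl 4-(tert-butyldimethylsilyloxy)benzoate | COc1cc([C@@H](O)[C@@H](COC(=O)c2ccc(O[Si](C)(C)C(C)(C)C)cc2)c2cc(Br)cc(OC)c2O[Si](C)(C)C(C)(C)C)ccc1O[Si](C)(C)C(C)(C)C | intermediate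
18 | (2R,3S)-3-acetoxy-2-[5-bromo-2-(tert-butyldimethylsilyloxy)-3-methoxyphenyl]-3-[4-(tert-butyldimethylsilyloxy)-3-methoxyphenyl]propyl 4-(tert-butyldimethylsilyloxy)benzoate | COc1cc([C@@H](OC(C)=O)[C@@H](COC(=O)c2ccc(O[Si](C)(C)C(C)(C)C)cc2)c2cc(Br)cc(OC)c2O[Si](C)(C)C(C)(C)C)ccc1O[Si](C)(C)C(C)(C)C | intermediate (precursor of the key step)
19 | (2R,3S)-3-acetoxy-2-(5-bromo-2-hydroxy-3-methoxyphenyl)-3-(4-hydroxy-3-methoxyphenyl)propyl 4-hydroxybenzoate (present as its phenoxides) | COc1cc([C@@H](OC(C)=O)[C@@H](COC(=O)c2ccc(O)cc2)c2cc(Br)cc(OC)c2O)ccc1O | intermediate (not isolated)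
20 | (2R)-2-(5-bromo-2-hydroxy-3-methoxyphenyl)-3-(3-methoxy-4-oxocyclohexa-2,5-dien-1-ylidene)propyl 4-hydroxybenzoate (p-quinone methide, ylidene geometry not defined) | COC1=CC(=C[C@@H](COC(=O)c2ccc(O)cc2)c2cc(Br)cc(OC)c2O)C=CC1=O | intermediate (not isolated)
21 | [(2S,3R)-5-bromo-2-(4-hydroxy-3-methoxyphenyl)-7-methoxy-2,3-dihydrobenzofuran-3-yl]methyl 4-hydroxybenzoate | COc1cc([C@H]2Oc3c(OC)cc(Br)cc3[C@@H]2COC(=O)c2ccc(O)cc2)ccc1O | intermediate (product of the key step)
22 | propargyl alcohol (prop-2-yn-1-ol) | C#CCO | starting material
23 | [(2S,3R)-2-(4-hydroxy-3-methoxyphenyl)-5-(3-hydroxyprop-1-yn-1-yl)-7-methoxy-2,3-dihydrobenzofuran-3-yl]methyl 4-hydroxybenzoate | COc1cc([C@H]2Oc3c(OC)cc(C#CCO)cc3[C@@H]2COC(=O)c2ccc(O)cc2)ccc1O | intermediate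
24 | [(2S,3R)-2-(4-hydroxy-3-methoxyphenyl)-5-[(Z)-3-hydroxyprop-1-en-1-yl]-7-methoxy-2,3-dihydrobenzofuran-3-yl]methyl 4-hydroxybenzoate | COc1cc([C@H]2Oc3c(OC)cc(/C=C\CO)cc3[C@@H]2COC(=O)c2ccc(O)cc2)ccc1O | intermediate
25 | [(2S,3R)-2-(4-hydroxy-3-methoxyphenyl)-7-methoxy-5-[(Z)-3-oxoprop-1-en-1-yl]-2,3-dihydrobenzofuran-3-yl]methyl 4-hydroxybenzoate | COc1cc([C@H]2Oc3c(OC)cc(/C=C\C=O)cc3[C@@H]2COC(=O)c2ccc(O)cc2)ccc1O | target

## Step count and least certain steps

Total step count: 15. Longest linear sequence: 13 steps (steps 1–5, 7, 8, 10–15).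

Step 12 (key step). The most likely failure is loss of a proton from C3 of quinone methide 20, which tautomerises it to a stilbene phenol. Cleavage of the C2 acetate by adventitious hydroxide before the 1,6-elimination would leave a benzylic alcohol that does not eliminate under these conditions, and incomplete trans selectivity is a lesser concern. The fallback closes the same bond under acid instead of base. It sets out from 17, skips the acetylation, and removes the three silyl groups with Bu4NF buffered by AcOH (THF, 0 °C), which gives (2R,3S)-2-(5-bromo-2-hydroxy-3-methoxyphenyl)-3-hydroxy-3-(4-hydroxy-3-methoxyphenyl)propyl 4-hydroxybenzoate F1. A catalytic sulfonic acid (TsOH or a sulfonic acid resin, CH2Cl2/MeCN, 0 °C) then ionises the p-hydroxybenzylic alcohol to the O-protonated quinone methide, which the ring A phenol captures in a dehydrative cyclisation of the kind long used for phenylcoumarans. The route is rejoined at 21.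

Step 7. The aryl-stabilised, ortho-substituted boron enolate may add slowly to the electron-rich aldehyde, and the adduct may revert by retro-aldol cleavage during work-up; weaker facial control than with alkyl imides is also possible. The fallback replaces the auxiliary by a catalytic reduction with dynamic kinetic resolution; it sets out from 5 and 10 and returns at 13.
- Acid 5 is esterified with Me3SiCHN2 (toluene/MeOH) to methyl 2-[5-bromo-2-(tert-butyldimethylsilyloxy)-3-methoxyphenyl]acetate F2.
- Aldehyde 10 is oxidised with NaClO2 to 4-(tert-butyldimethylsilyloxy)-3-methoxybenzoic acid F3 and converted with (COCl)2 and catalytic DMF into 4-(tert-butyldimethylsilyloxy)-3-methoxybenzoyl chloride F4.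
- The lithium enolate of F2 (LiN(SiMe3)2, 2 equiv, THF, −78 °C) is C-acylated by F4 in a crossed Claisen condensation to racemic methyl 2-[5-bromo-2-(tert-butyldimethylsilyloxy)-3-methoxyphenyl]-3-[4-(tert-butyldimethylsilyloxy)-3-methoxyphenyl]-3-oxopropanoate F5.
- Transfer hydrogenation with RuCl(p-cymene)[(S,S)-TsDPEN] in HCO2H/Et3N reduces the ketone while the acidic alpha centre racemises, and should give methyl (2S,3S)-2-[5-bromo-2-(tert-butyldimethylsilyloxy)-3-methoxyphenyl]-3-hydroxy-3-[4-(tert-butyldimethylsilyloxy)-3-methoxyphenyl]propanoate F6.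
- The minor diastereomer must be removed by chromatography here, because it would lead to the enantiomer of 21. LiBH4 then reduces F6 to 13.
- The syn course is assumed; if the anti isomer prevailed, the (R,R) catalyst would be used, since only the alpha centre survives step 12.

Step 15. The Z-enal may isomerise to the E isomer on the oxide surface or during isolation, and the ring C phenol may be oxidised on long contact. The fallback makes the aldehyde without any oxidation; it sets out from 21 and returns at 25. Sonogashira coupling of 21 with 3,3-diethoxypropyne A3 under the conditions of step 13 gives [(2S,3R)-5-(3,3-diethoxyprop-1-yn-1-yl)-2-(4-hydroxy-3-methoxyphenyl)-7-methoxy-2,3-dihydrobenzofuran-3-yl]methyl 4-hydroxybenzoate F8. Semihydrogenation over Pd/CaCO3 poisoned with Pb(OAc)2 gives the (Z)-3,3-diethoxyprop-1-enyl compound [(2S,3R)-5-[(Z)-3,3-diethoxyprop-1-en-1-yl]-2-(4-hydroxy-3-methoxyphenyl)-7-methoxy-2,3-dihydrobenzofuran-3-yl]methyl 4-hydroxybenzoate F9. Hydrolysis of the acetal on wet silica gel with oxalic acid at 0 °C then releases 25.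

Step 13. Oxidative addition into the electron-rich C5–Br bond may be slow, and under copper and amine the alkyne may homocouple or the phenoxides may degrade on warming. The fallback is a Stille coupling under neutral conditions; it sets out from 21 and returns at 24, so it also replaces step 14. The reagent (Z)-3-(tributylstannyl)prop-2-en-1-ol F7 is made from 22 by trans-hydroalumination with LiAlH4 and trapping of the vinylalanate with Bu3SnOTf. Coupling of 21 with F7 (Pd(PPh3)4, a complex of zerovalent palladium, or Pd2(dba)3/P(t-Bu)3 with CsF, dioxane, 60–80 °C) transfers the alkenyl group with retention and gives 24 directly.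

Step 10. Over-acylation at the secondary hydroxyl or a benzoyl shift from the primary to the secondary oxygen would lower the yield of 17. The fallback activates the alcohol instead of the acid: a Mitsunobu esterification of 13 with 16 (PPh3, diisopropyl azodicarboxylate, THF, 0 °C), in which the unhindered primary alcohol forms the alkoxyphosphonium ion first. It sets out from 13 and 16, returns at 17, and makes no new compound.

## Further compounds

F1 | step 12 | (2R,3S)-2-(5-bromo-2-hydroxy-3-methoxyphenyl)-3-hydroxy-3-(4-hydroxy-3-methoxyphenyl)propyl 4-hydroxybenzoate | COc1cc([C@@H](O)[C@@H](COC(=O)c2ccc(O)cc2)c2cc(Br)cc(OC)c2O)ccc1O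
F2 | step 7 | methyl 2-[5-bromo-2-(tert-butyldimethylsilyloxy)-3-methoxyphenyl]acetate | COC(=O)Cc1cc(Br)cc(OC)c1O[Si](C)(C)C(C)(C)C
F3 | step 7 | 4-(tert-butyldimethylsilyloxy)-3-methoxybenzoic acid | COc1cc(C(=O)O)ccc1O[Si](C)(C)C(C)(C)C
F4 | step 7 | 4-(tert-butyldimethylsilyloxy)-3-methoxybenzoyl chloride | COc1cc(C(=O)Cl)ccc1O[Si](C)(C)C(C)(C)C
F5 | step 7 | methyl 2-[5-bromo-2-(tert-butyldimethylsilyloxy)-3-methoxyphenyl]-3-[4-(tert-butyldimethylsilyloxy)-3-methoxyphenyl]-3-oxopropanoate (racemic) | COC(=O)C(C(=O)c1ccc(O[Si](C)(C)C(C)(C)C)c(OC)c1)c1cc(Br)cc(OC)c1O[Si](C)(C)C(C)(C)C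
F6 | step 7 | methyl (2S,3S)-2-[5-bromo-2-(tert-butyldimethylsilyloxy)-3-methoxyphenyl]-3-hydroxy-3-[4-(tert-butyldimethylsilyloxy)-3-methoxyphenyl]propanoate | COc1cc([C@@H](O)[C@@H](C(=O)OC)c2cc(Br)cc(OC)c2O[Si](C)(C)C(C)(C)C)ccc1O[Si](C)(C)C(C)(C)C
F0 | step 10 | none | none
F7 | step 13 | (Z)-3-(tributylstannyl)prop-2-en-1-ol | CCCC[Sn](CCCC)(CCCC)/C=C\CO
F8 | step 15 | [(2S,3R)-5-(3,3-diethoxyprop-1-yn-1-yl)-2-(4-hydroxy-3-methoxyphenyl)-7-methoxy-2,3-dihydrobenzofuran-3-yl]methyl 4-hydroxybenzoate | COc1cc([C@H]2Oc3c(OC)cc(C#CC(OCC)OCC)cc3[C@@H]2COC(=O)c2ccc(O)cc2)ccc1O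
F9 | step 15 | [(2S,3R)-5-[(Z)-3,3-diethoxyprop-1-en-1-yl]-2-(4-hydroxy-3-methoxyphenyl)-7-methoxy-2,3-dihydrobenzofuran-3-yl]methyl 4-hydroxybenzoate | COc1cc([C@H]2Oc3c(OC)cc(/C=C\C(OCC)OCC)cc3[C@@H]2COC(=O)c2ccc(O)cc2)ccc1O
A1 | alternative 1 | (2S,3R)-3-(tert-butyldimethylsilyloxymethyl)-5-(diethoxymethyl)-7-methoxy-2-(3-methoxy-4-triisopropylsilyloxyphenyl)-2,3-dihydrobenzofuran-4-ol | COc1cc([C@H]2Oc3c(OC)cc(C(OCC)OCC)c(O)c3[C@@H]2CO[Si](C)(C)C(C)(C)C)ccc1O[Si](C(C)C)(C(C)C)C(C)C
A2 | alternative 1 | pentacarbonyl{[(2S,3R)-3-(tert-butyldimethylsilyloxymethyl)-2-(3-methoxy-4-triisopropylsilyloxyphenyl)-2,3-dihydrofuran-5-yl](methoxy)methylidene}chromium, a Cr(CO)5 carbene complex | COc1cc([C@H]2OC(C(OC)=[Cr](=C=O)(=C=O)(=C=O)(=C=O)=C=O)=C[C@@H]2CO[Si](C)(C)C(C)(C)C)ccc1O[Si](C(C)C)(C(C)C)C(C)C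
A3 | alternative 1 | 3,3-diethoxypropyne | C#CC(OCC)OCC
A4 | alternative 2 | (2S,3R)-5-bromo-3-(tert-butyldimethylsilyloxymethyl)-7-methoxy-2-(3-methoxy-4-triisopropylsilyloxyphenyl)-2,3-dihydrobenzofuran | COc1cc([C@H]2Oc3c(OC)cc(Br)cc3[C@@H]2CO[Si](C)(C)C(C)(C)C)ccc1O[Si](C(C)C)(C(C)C)C(C)C
A5 | alternative 2 | 4-bromo-2-[2-(tert-butyldimethylsilyloxy)-1-(4-methylbenzenesulfonyl)ethyl]-6-methoxyphenol (racemic) | COc1cc(Br)cc(C(CO[Si](C)(C)C(C)(C)C)S(=O)(=O)c2ccc(C)cc2)c1O
A6 | alternative 2 | 1-[3-methoxy-4-(triisopropylsilyloxy)benzyl]tetrahydrothiophenium bromide | COc1cc(C[S+]2CCCC2)ccc1O[Si](C(C)C)(C(C)C)C(C)C.[Br-]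
A7 | alternative 3 | (2S,3R)-3-(tert-butyldimethylsilyloxymethyl)-7-methoxy-2-(3-methoxy-4-triisopropylsilyloxyphenyl)-2,3-dihydrobenzofuran-5-carbaldehyde | COc1cc([C@H]2Oc3c(OC)cc(C=O)cc3[C@@H]2CO[Si](C)(C)C(C)(C)C)ccc1O[Si](C(C)C)(C(C)C)C(C)C
A8 | alternative 3 | 3-[(2R,3S)-1-(tert-butyldimethylsilyloxy)-3-hydroxy-3-(3-methoxy-4-triisopropylsilyloxyphenyl)propan-2-yl]-4-fluoro-5-methoxybenzaldehyde | COc1cc([C@@H](O)[C@@H](CO[Si](C)(C)C(C)(C)C)c2cc(C=O)cc(OC)c2F)ccc1O[Si](C(C)C)(C(C)C)C(C)C
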